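**Retrosynthetic overview**

1. Rings A and B are the same unit, 3,4,5-trimethoxyphenol 1. Ortho-formylation of 1 (through benzylic alcohol 2) gives salicylaldehyde 3 for ring A, and the purchased ortho-acetyl analogue 4 supplies ring B with its 6'-OH already in place.
2. C–C union: acid-mediated aldol condensation of 3 with 4 gives chalcone 5. Ring C, the only ring formed, closes at once by C–O bond formation to give 2'-hydroxyflavylium salt 6; the two aryl halves of 5 are identical, so ring closure through either phenol leads to the same flavone skeleton.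
3. Key disconnection: the C4=O bond of the flavone, made from the C4–H of 6 by oxygen-atom transfer from pyridine N-oxide (adduct 7) to give flavone 8.
4. Last disconnection: 5-OH from 5-OMe by chelation-controlled ether cleavage (boron chelate 9) to give target 10.
5. Read backwards: 10 ⇐ 8 ⇐ 6 ⇐ 3 + 4; 3 ⇐ 1.

Assumption: the target has no stereocentre and no configurationally stable axis, so "the single enantiomer given" is read as the one achiral compound drawn.

**Route**

Step 1
Reactants: 1 3,4,5-trimethoxyphenol
Product: 3 6-hydroxy-2,3,4-trimethoxybenzaldehyde, via benzylic alcohol 2 (not isolated)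
Conditions: (CH2O)n (6 equiv), MgCl2 (2 equiv), Et3N (4 equiv), MeCN, reflux, 4 h; then 1 M HCl
Reagents that add atoms: formaldehyde (from paraformaldehyde), C=O
Why: Casnati–Skattebøl magnesium-mediated ortho-formylation: the chloromagnesium phenoxide of 1 delivers formaldehyde to the ortho carbon through a six-membered chelate (the two ortho positions are equivalent, so one regioisomer forms), and a second formaldehyde oxidises the benzylic alkoxide of 2 by Oppenauer-type hydride transfer; no stereocentre is formed.

Step 2
Reactants: 3 6-hydroxy-2,3,4-trimethoxybenzaldehyde, 4 1-(6-hydroxy-2,3,4-trimethoxyphenyl)ethan-1-one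
Product: 6 2-(6-hydroxy-2,3,4-trimethoxyphenyl)-5,6,7-trimethoxychromenylium trifluoromethanesulfonate, via chalcone 5 (not isolated)
Conditions: TfOH (2 equiv), AcOH, 25 °C, 24 h; then Et2O, filtration
Reagents that add atoms: trifluoromethanesulfonic acid, OS(=O)(=O)C(F)(F)F
Why: Acid-catalysed Claisen–Schmidt (aldol) condensation followed by Robinson-type flavylium ring closure: chalcone 5 isomerises E/Z under acid, the aldehyde-side phenol adds to the protonated ketone and loss of water gives the aromatic benzopyrylium cation, which is the thermodynamic sink in strong acid and precipitates as its triflate; no stereocentre is formed.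

Step 3
Reactants: 6 2-(6-hydroxy-2,3,4-trimethoxyphenyl)-5,6,7-trimethoxychromenylium trifluoromethanesulfonate
Product: 8 2-(6-hydroxy-2,3,4-trimethoxyphenyl)-5,6,7-trimethoxy-4H-chromen-4-one, via N-alkoxypyridinium adduct 7 (not isolated)
Conditions: pyridine N-oxide (3 equiv), 4 Å MS, MeCN, 60 °C, 6 h
Reagents that add atoms: pyridine N-oxide, [O-][n+]1ccccc1
Why: Proposed new method: oxygen-atom transfer from an N-oxide to the C4–H of a flavylium cation, in which the N-oxide oxygen adds reversibly at the two electrophilic positions of 6, the C2 adduct (shielded by the 2',6'-disubstituted aryl group and lacking a hydrogen to lose) only reverts, whereas the C4 adduct 7 is an N-alkoxypyridinium salt whose doubly activated benzylic/allylic C4–H is removed by excess N-oxide or liberated pyridine with N–O cleavage, expelling pyridine and forming the C4=O bond of the 4-pyranone irreversibly, while water or hydroxide would instead give the C2 hemiketal and ring-opened chalcone; the closest known reaction types are the Ganem oxidation of benzylic halides through N-alkoxypyridinium salts, the Kornblum oxidation and the Decker oxidation of pyridinium salts to pyridones; no stereocentre remains in 8.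

Step 4
Reactants: 8 2-(6-hydroxy-2,3,4-trimethoxyphenyl)-5,6,7-trimethoxy-4H-chromen-4-one
Product: 10 5-hydroxy-2-(6-hydroxy-2,3,4-trimethoxyphenyl)-6,7-dimethoxy-4H-chromen-4-one, via boron chelate 9 (not isolated)
Conditions: BCl3 (3 equiv, 1 M in CH2Cl2), CH2Cl2, −78 to 0 °C, 2 h; then H2O
Reagents that add atoms: none
Why: Chelation-controlled Lewis-acid ether cleavage: BCl3 bound to the C4 carbonyl forms a six-membered chelate with the peri 5-methoxy oxygen and chloride removes only that methyl group, as in the standard 5-O-demethylation of polymethoxyflavones, while the non-chelated methyl ethers survive at 0 °C and the ring B aryloxyborane is hydrolysed back to the phenol on work-up; no stereocentre is involved.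

**Compound list**

1 | 3,4,5-trimethoxyphenol | COc1cc(O)cc(OC)c1OC | starting material
2 | 2-(hydroxymethyl)-3,4,5-trimethoxyphenol (present as its chloromagnesium salt) | COc1cc(O)c(CO)c(OC)c1OC | intermediate
3 | 6-hydroxy-2,3,4-trimethoxybenzaldehyde | COc1cc(O)c(C=O)c(OC)c1OC | intermediate
4 | 1-(6-hydroxy-2,3,4-trimethoxyphenyl)ethan-1-one | CC(=O)c1c(O)cc(OC)c(OC)c1OC | starting material
5 | (E)-1,3-bis(6-hydroxy-2,3,4-trimethoxyphenyl)prop-2-en-1-one | COc1cc(O)c(/C=C/C(=O)c2c(O)cc(OC)c(OC)c2OC)c(OC)c1OC | intermediate
6 | 2-(6-hydroxy-2,3,4-trimethoxyphenyl)-5,6,7-trimethoxychromenylium trifluoromethanesulfonate | COc1cc(O)c(-c2ccc3c(OC)c(OC)c(OC)cc3[o+]2)c(OC)c1OC.[O-]S(=O)(=O)C(F)(F)F | intermediate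
7 | 1-{[2-(6-hydroxy-2,3,4-trimethoxyphenyl)-5,6,7-trimethoxy-4H-chromen-4-yl]oxy}pyridin-1-ium trifluoromethanesulfonate (racemic at C4, transient) | COc1cc(O)c(C2=CC(O[n+]3ccccc3)c3c(OC)c(OC)c(OC)cc3O2)c(OC)c1OC.[O-]S(=O)(=O)C(F)(F)F | intermediate
8 | 2-(6-hydroxy-2,3,4-trimethoxyphenyl)-5,6,7-trimethoxy-4H-chromen-4-one | COc1cc(O)c(-c2cc(=O)c3c(OC)c(OC)c(OC)cc3o2)c(OC)c1OC | intermediate
9 | 5-O,6'-O-bis(dichloroboryl) derivative of the 5-demethylated flavone (5-O–BCl2 chelated to the C4 carbonyl) | COc1cc(OB(Cl)Cl)c(-c2cc(=O)c3c(OB(Cl)Cl)c(OC)c(OC)cc3o2)c(OC)c1OC | intermediate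
10 | 5-hydroxy-2-(6-hydroxy-2,3,4-trimethoxyphenyl)-6,7-dimethoxy-4H-chromen-4-one (5,6'-dihydroxy-6,7,2',3',4'-pentamethoxyflavone) | COc1cc(O)c(-c2cc(=O)c3c(O)c(OC)c(OC)cc3o2)c(OC)c1OC | target

**Step count and risks**

Total step count: 4. Longest linear sequence: 4 steps (1 → 3 → 6 → 8 → 10); compound 4 is purchased.

The three steps most likely to fail:

Step 3 (the proposed new oxygen transfer). The electron-rich cation may form too little of the C4 adduct, the liberated pyridine may convert 6 into its neutral quinoidal base, and traces of water divert 6 to the chalcone. The fallback uses known chemistry only, sets out from 6 and comes back at 8. Compound 6 is stirred in MeOH/H2O buffered with NaOAc (pH about 5, 50 °C); water adds at C2, the hemiketal opens, and the cation becomes chalcone 5 in equilibrium with its ring-closed isomer, racemic 2-(6-hydroxy-2,3,4-trimethoxyphenyl)-5,6,7-trimethoxychroman-4-one F1. The crude mixture is heated with I2 (10 mol %) in DMSO at 120 °C, the classical oxidative cyclisation of 2'-hydroxychalcones and dehydrogenation of flavanones, which converts both species into 8.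

Step 2 (condensation and ring closure). Both partners are ortho,ortho'-disubstituted and electron-rich, so the aldol step may be slow. The flavylium C4 can also be attacked by the electron-rich arene C–H of 3 or 4, and some flavanone may form instead of the cation. The fallback sets out from 3 (with 4) and comes back at 8, so it also bypasses 6. Compound 3 is protected with MOMCl and iPr2NEt in CH2Cl2 as 2,3,4-trimethoxy-6-(methoxymethoxy)benzaldehyde F2. Base-mediated Claisen–Schmidt condensation with 4 (KOH, EtOH, 25 °C) gives (E)-1-(6-hydroxy-2,3,4-trimethoxyphenyl)-3-[2,3,4-trimethoxy-6-(methoxymethoxy)phenyl]prop-2-en-1-one F3. Oxidative cyclisation with I2 (cat.) in DMSO at 120 °C gives 5,6,7-trimethoxy-2-[2,3,4-trimethoxy-6-(methoxymethoxy)phenyl]-4H-chromen-4-one F4, and HCl in MeOH at 50 °C removes the methoxymethyl group to give 8.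

Step 4 (selective demethylation). Once the 5-O–B chelate exists the neighbouring 6-methoxy group, or the central methoxy group of ring B, may also be cleaved, and the ring B aryloxyborane may precipitate and stall the reaction. The fallback sets out from 8 and comes back at 10. The 6'-hydroxyl is first masked with Ac2O, pyridine and DMAP as 3,4,5-trimethoxy-2-(5,6,7-trimethoxy-4-oxo-4H-chromen-2-yl)phenyl acetate F5, so that the carbonyl chelate is the only site that binds the Lewis acid. Demethylation with AlCl3 in MeCN at 25 °C then gives 2-(5-hydroxy-6,7-dimethoxy-4-oxo-4H-chromen-2-yl)-3,4,5-trimethoxyphenyl acetate F6, and K2CO3 in MeOH removes the acetate to give 10.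

**Further compounds**

F1 | step 3 | 2-(6-hydroxy-2,3,4-trimethoxyphenyl)-5,6,7-trimethoxychroman-4-one (racemic) | COc1cc(O)c(C2CC(=O)c3c(OC)c(OC)c(OC)cc3O2)c(OC)c1OC
F2 | step 2 | 2,3,4-trimethoxy-6-(methoxymethoxy)benzaldehyde | COCOc1cc(OC)c(OC)c(OC)c1C=O
F3 | step 2 | (E)-1-(6-hydroxy-2,3,4-trimethoxyphenyl)-3-[2,3,4-trimethoxy-6-(methoxymethoxy)phenyl]prop-2-en-1-one | COCOc1cc(OC)c(OC)c(OC)c1/C=C/C(=O)c1c(O)cc(OC)c(OC)c1OC
F4 | step 2 | 5,6,7-trimethoxy-2-[2,3,4-trimethoxy-6-(methoxymethoxy)phenyl]-4H-chromen-4-one | COCOc1cc(OC)c(OC)c(OC)c1-c1cc(=O)c2c(OC)c(OC)c(OC)cc2o1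
F5 | step 4 | 3,4,5-trimethoxy-2-(5,6,7-trimethoxy-4-oxo-4H-chromen-2-yl)phenyl acetate | COc1cc(OC(C)=O)c(-c2cc(=O)c3c(OC)c(OC)c(OC)cc3o2)c(OC)c1OC
F6 | step 4 | 2-(5-hydroxy-6,7-dimethoxy-4-oxo-4H-chromen-2-yl)-3,4,5-trimethoxyphenyl acetate | COc1cc(OC(C)=O)c(-c2cc(=O)c3c(O)c(OC)c(OC)cc3o2)c(OC)c1OC
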